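**Retrosynthetic overview**
1. Target 13 ⇐ 12 by removal of two O-allyl groups (5-OH, 4'-OH) with zerovalent palladium. Rings A and B are bought as benzenes, and ring C is the only ring that is built.
2. 12 ⇐ 11: ring C is closed through the C3–C4 bond by a carbene-catalysed enantioselective intramolecular crossed benzoin reaction of an achiral keto-aldehyde. This one step makes the chromanone ring, the C4 ketone, the C3 tertiary alcohol and its (S) configuration.
3. Enabling feature: the α-ketol C4(=O)–C3(OH) inside ring C. C4 is an aryl carbonyl on ring A (a latent ArCHO); C3 is a fully substituted carbinol carrying ring B and C2H2–O1 (a latent aryl ketone five atoms away). Two carbonyl carbons of like polarity are joined after polarity reversal of the aldehyde.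
4. 11 ⇐ phenol 10 + α-bromoketone 8 (Williamson ether, O1–C2 bond); 10 comes from monoallylation of 2,6-dihydroxy-4-methoxybenzaldehyde 9.
5. 8 ⇐ 2,4-dihydroxyacetophenone 1: O-allylation and Claisen rearrangement (C3' carbon), cross-metathesis (prenyl), O-allylation, O-methylation, α-bromination.

Key step: step 9

Assumption: the (5aS,10bR) antipode of the aminoindanol-derived triazolium salt is taken to direct attack on the Re face of the ketone and so give (3S); should a first run show the opposite sense, the equally available (5aR,10bS) salt is used with no other change.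

**Step 1**
Reactants: 1 2,4-dihydroxyacetophenone
Product: 2 1-[2-hydroxy-4-(prop-2-en-1-yloxy)phenyl]ethan-1-one
Conditions: allyl bromide (1.1 equiv), K2CO3, acetone, reflux
Reagents that add atoms: allyl bromide, C=CCBr
Why: Williamson etherification should occur only at the 4-OH, because the 2-OH is held in a hydrogen bond to the acetyl group and is much less nucleophilic.

**Step 2**
Reactants: 2 1-[2-hydroxy-4-(prop-2-en-1-yloxy)phenyl]ethan-1-one
Product: 3 1-[2,4-dihydroxy-3-(prop-2-en-1-yl)phenyl]ethan-1-one
Conditions: N,N-diethylaniline, 200 °C, argon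
Reagents that add atoms: none
Why: Aromatic Claisen rearrangement ([3,3]-sigmatropic shift, then tautomerisation) should deliver the allyl group to C3 between the two oxygens, the site favoured over C5 in chelated 2-hydroxyacetophenones.

**Step 3**
Reactants: 3 1-[2,4-dihydroxy-3-(prop-2-en-1-yl)phenyl]ethan-1-one
Product: 4 1-[2,4-dihydroxy-3-(3-methylbut-2-en-1-yl)phenyl]ethan-1-one
Conditions: 2-methyl-2-butene (excess), second-generation Grubbs catalyst RuCl2(=CHPh)(H2IMes)(PCy3) (3 mol %), CH2Cl2, 40 °C
Reagents that add atoms: 2-methyl-2-butene, CC=C(C)C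
Why: Olefin cross-metathesis of the terminal allyl group with excess 2-methyl-2-butene should exchange the =CH2 end for =CMe2 with loss of propene, a standard conversion of an allylarene into a prenylarene that tolerates free phenols and creates no alkene geometry.

**Step 4**
Reactants: 4 1-[2,4-dihydroxy-3-(3-methylbut-2-en-1-yl)phenyl]ethan-1-one
Product: 5 1-[2-hydroxy-3-(3-methylbut-2-en-1-yl)-4-(prop-2-en-1-yloxy)phenyl]ethan-1-one
Conditions: allyl bromide (1.1 equiv), K2CO3, acetone, reflux
Reagents that add atoms: allyl bromide, C=CCBr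
Why: Williamson etherification, again selective for the non-chelated 4-OH, installs the O-allyl protecting group that the last step removes under nearly neutral conditions.

**Step 5**
Reactants: 5 1-[2-hydroxy-3-(3-methylbut-2-en-1-yl)-4-(prop-2-en-1-yloxy)phenyl]ethan-1-one
Product: 6 1-[2-methoxy-3-(3-methylbut-2-en-1-yl)-4-(prop-2-en-1-yloxy)phenyl]ethan-1-one
Conditions: MeI, K2CO3, DMF, 40 °C
Reagents that add atoms: iodomethane, CI
Why: Williamson O-methylation of the only remaining acidic site, the chelated 2-OH, which needs a polar solvent and gentle warming but has no competitor.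

**Step 6**
Reactants: 6 1-[2-methoxy-3-(3-methylbut-2-en-1-yl)-4-(prop-2-en-1-yloxy)phenyl]ethan-1-one
Product: 8 2-bromo-1-[2-methoxy-3-(3-methylbut-2-en-1-yl)-4-(prop-2-en-1-yloxy)phenyl]ethan-1-one, via trimethylsilyl enol ether 7 (not isolated)
Conditions: TMSOTf, Et3N, CH2Cl2, 0 °C; then NBS, THF, −78 °C
Reagents that add atoms: N-bromosuccinimide, O=C1CCC(=O)N1Br; trimethylsilyl trifluoromethanesulfonate, C[Si](C)(C)OS(=O)(=O)C(F)(F)F (its silyl group stays in 7 only)
Why: Soft enolisation of the methyl ketone followed by electrophilic α-bromination of the silyl enol ether with NBS should be selective, because at −78 °C the enol ether is far more nucleophilic than the prenyl and allyl double bonds or the arene.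

**Step 7**
Reactants: 9 2,6-dihydroxy-4-methoxybenzaldehyde
Product: 10 2-hydroxy-4-methoxy-6-(prop-2-en-1-yloxy)benzaldehyde
Conditions: allyl bromide (1.05 equiv), K2CO3 (1.1 equiv), acetone, rt
Reagents that add atoms: allyl bromide, C=CCBr
Why: Williamson monoallylation should stop after one alkylation, because the two hydroxyls of 9 are equivalent and the one that remains is locked in a strong hydrogen bond to the aldehyde.

**Step 8**
Reactants: 8 2-bromo-1-[2-methoxy-3-(3-methylbut-2-en-1-yl)-4-(prop-2-en-1-yloxy)phenyl]ethan-1-one; 10 2-hydroxy-4-methoxy-6-(prop-2-en-1-yloxy)benzaldehyde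
Product: 11 4-methoxy-2-{2-[2-methoxy-3-(3-methylbut-2-en-1-yl)-4-(prop-2-en-1-yloxy)phenyl]-2-oxoethoxy}-6-(prop-2-en-1-yloxy)benzaldehyde
Conditions: K2CO3, acetone, rt
Reagents that add atoms: none
Why: Williamson etherification (SN2 of the phenoxide on a phenacyl-type bromide, a very reactive alkylating agent) should proceed at room temperature with a weak base, mild enough to leave the new enolisable ketone and the aldehyde untouched.

**Step 9**
Reactants: 11 4-methoxy-2-{2-[2-methoxy-3-(3-methylbut-2-en-1-yl)-4-(prop-2-en-1-yloxy)phenyl]-2-oxoethoxy}-6-(prop-2-en-1-yloxy)benzaldehyde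
Product: 12 (3S)-3-hydroxy-7-methoxy-3-[2-methoxy-3-(3-methylbut-2-en-1-yl)-4-(prop-2-en-1-yloxy)phenyl]-5-(prop-2-en-1-yloxy)-2,3-dihydro-4H-chromen-4-one
Conditions: (5aS,10bR)-2-(pentafluorophenyl)-5a,10b-dihydro-4H,6H-indeno[2,1-b][1,2,4]triazolo[4,3-d][1,4]oxazin-2-ium tetrafluoroborate (10–20 mol %), Et3N (10–20 mol %), 4 Å molecular sieves, toluene, rt, argon
Reagents that add atoms: none
Why: The triazolylidene released by Et3N adds to the aldehyde of 11 and proton transfer gives the catalyst-bound enaminol, an acyl-anion equivalent, whose nucleophilic carbon attacks the aryl ketone carbonyl; proton transfer and loss of the carbene then give the α-ketol and return the catalyst. The closest known reaction type is the carbene-catalysed enantioselective intramolecular crossed aldehyde–ketone benzoin reaction of 2-(2-aryl-2-oxoethoxy)benzaldehydes to 3-aryl-3-hydroxychroman-4-ones. Ring C is closed in the 6-exo-trig mode, by attack of the acyl-anion carbon (the future C4) on the ketone carbon (the future C3) across the tether C4a–C8a–O1–C2. The new stereocentre C3 is controlled by the catalyst: the indane backbone shields one face of the enaminol, and the short tether together with the O–H···O=C hydrogen bond of the proton-transfer transition state fixes how the ketone lies over the open face, so that its Re face should be attacked and the (3S) carbinol should result. The step needs chemoselectivity (benzoin closure faster than base-induced aldol condensation of the enolisable OCH2 ketone onto the aldehyde) and facial selectivity; the first is secured because only the aldehyde can form the acyl-anion equivalent while the ketone waits five atoms away, with a weak amine base and an electron-poor N-pentafluorophenyl triazolium keeping enolate concentration low, and the second by the rigid aminoindanol-derived carbene. Since C3 of 12 carries no hydrogen, the product cannot racemise by enolisation.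

**Step 10**
Reactants: 12 (3S)-3-hydroxy-7-methoxy-3-[2-methoxy-3-(3-methylbut-2-en-1-yl)-4-(prop-2-en-1-yloxy)phenyl]-5-(prop-2-en-1-yloxy)-2,3-dihydro-4H-chromen-4-one
Product: 13 (3S)-3,5-dihydroxy-3-[4-hydroxy-2-methoxy-3-(3-methylbut-2-en-1-yl)phenyl]-7-methoxy-2,3-dihydro-4H-chromen-4-one
Conditions: Pd(PPh3)4 (5 mol %), morpholine (10 equiv), THF, rt
Reagents that add atoms: none
Why: Tsuji–Trost deallylation: zerovalent palladium ionises both aryl allyl ethers to allylpalladium complexes that morpholine intercepts, while the C-prenyl group has no leaving group and C3, having no hydrogen, cannot epimerise under these nearly neutral conditions.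

**Compound list**
1 | 1-(2,4-dihydroxyphenyl)ethan-1-one (2,4-dihydroxyacetophenone) | CC(=O)c1ccc(O)cc1O | starting material
2 | 1-[2-hydroxy-4-(prop-2-en-1-yloxy)phenyl]ethan-1-one | CC(=O)c1ccc(OCC=C)cc1O | intermediate
3 | 1-[2,4-dihydroxy-3-(prop-2-en-1-yl)phenyl]ethan-1-one | CC(=O)c1ccc(O)c(CC=C)c1O | intermediate
4 | 1-[2,4-dihydroxy-3-(3-methylbut-2-en-1-yl)phenyl]ethan-1-one | CC(=O)c1ccc(O)c(CC=C(C)C)c1O | intermediate
5 | 1-[2-hydroxy-3-(3-methylbut-2-en-1-yl)-4-(prop-2-en-1-yloxy)phenyl]ethan-1-one | CC(=O)c1ccc(OCC=C)c(CC=C(C)C)c1O | intermediate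
6 | 1-[2-methoxy-3-(3-methylbut-2-en-1-yl)-4-(prop-2-en-1-yloxy)phenyl]ethan-1-one | CC(=O)c1ccc(OCC=C)c(CC=C(C)C)c1OC | intermediate
7 | trimethyl({1-[2-methoxy-3-(3-methylbut-2-en-1-yl)-4-(prop-2-en-1-yloxy)phenyl]ethenyl}oxy)silane | C=C(O[Si](C)(C)C)c1ccc(OCC=C)c(CC=C(C)C)c1OC | intermediate
8 | 2-bromo-1-[2-methoxy-3-(3-methylbut-2-en-1-yl)-4-(prop-2-en-1-yloxy)phenyl]ethan-1-one | BrCC(=O)c1ccc(OCC=C)c(CC=C(C)C)c1OC | intermediate
9 | 2,6-dihydroxy-4-methoxybenzaldehyde | COc1cc(O)c(C=O)c(O)c1 | starting material
10 | 2-hydroxy-4-methoxy-6-(prop-2-en-1-yloxy)benzaldehyde | COc1cc(O)c(C=O)c(OCC=C)c1 | intermediate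
11 | 4-methoxy-2-{2-[2-methoxy-3-(3-methylbut-2-en-1-yl)-4-(prop-2-en-1-yloxy)phenyl]-2-oxoethoxy}-6-(prop-2-en-1-yloxy)benzaldehyde | COc1cc(OCC=C)c(C=O)c(OCC(=O)c2ccc(OCC=C)c(CC=C(C)C)c2OC)c1 | intermediate
12 | (3S)-3-hydroxy-7-methoxy-3-[2-methoxy-3-(3-methylbut-2-en-1-yl)-4-(prop-2-en-1-yloxy)phenyl]-5-(prop-2-en-1-yloxy)-2,3-dihydro-4H-chromen-4-one | COc1cc(OCC=C)c2c(c1)OC[C@@](O)(c1ccc(OCC=C)c(CC=C(C)C)c1OC)C2=O | intermediate
13 | (3S)-3,5-dihydroxy-3-[4-hydroxy-2-methoxy-3-(3-methylbut-2-en-1-yl)phenyl]-7-methoxy-2,3-dihydro-4H-chromen-4-one | COc1cc(O)c2c(c1)OC[C@@](O)(c1ccc(O)c(CC=C(C)C)c1OC)C2=O | target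

**Total steps:** 10. **Longest linear sequence:** 9 (steps 1–6, 8, 9, 10).

**Steps most likely to fail**

Step 9. Carbene addition to the electron-rich aldehyde flanked by two ortho alkoxy groups may be slow, so that base-induced intramolecular aldol condensation of the OCH2 ketone (benzofuran formation) competes, and facial discrimination at the aryl ketone may be incomplete. The fallback sets out from 11 and comes back at 12. It gives up catalyst control of the stereocentre: ring C is closed with a small achiral thiazolylidene (3-benzyl-5-(2-hydroxyethyl)-4-methylthiazolium chloride, DBU, t-BuOH, 40 °C), a known racemic crossed aldehyde–ketone benzoin cyclisation, to give racemic 3-hydroxy-7-methoxy-3-[2-methoxy-3-(3-methylbut-2-en-1-yl)-4-(prop-2-en-1-yloxy)phenyl]-5-(prop-2-en-1-yloxy)-2,3-dihydro-4H-chromen-4-one F1. The enantiomers are then separated by preparative chromatography on an amylose tris(3,5-dimethylphenylcarbamate) stationary phase; the (3S) isomer is 12 and the (3R)-enantiomer of 12 F2 is set aside.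

Step 8. The carbonate base may enolise the newly formed aryloxymethyl ketone, which then condenses onto the ortho aldehyde (benzofuran formation), while alkylation of the chelated phenol is sluggish. The fallback sets out from 8 and 10 and comes back at 11. It carries the ketone through the etherification at the alcohol oxidation level: 8 is reduced (NaBH4, MeOH, 0 °C) to racemic 2-bromo-1-[2-methoxy-3-(3-methylbut-2-en-1-yl)-4-(prop-2-en-1-yloxy)phenyl]ethan-1-ol F3. With 10 and K2CO3 in DMF at 60 °C this closes in the flask to racemic 2-[2-methoxy-3-(3-methylbut-2-en-1-yl)-4-(prop-2-en-1-yloxy)phenyl]oxirane F4, which the phenoxide should open at the terminal carbon to racemic 2-{2-hydroxy-2-[2-methoxy-3-(3-methylbut-2-en-1-yl)-4-(prop-2-en-1-yloxy)phenyl]ethoxy}-4-methoxy-6-(prop-2-en-1-yloxy)benzaldehyde F5, a compound with no enolisable ketone. Dess–Martin periodinane (NaHCO3, CH2Cl2, rt) then oxidises the secondary alcohol to give 11.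

Step 6. Electrophilic bromine may attack the prenyl double bond or the activated arene position ortho to the allyloxy group, or over-brominate the ketone. The fallback sets out from 6 (with 10) and comes back at 11, bypassing 8 and step 8. It puts oxygen instead of bromine on the α-carbon: the potassium enolate of 6 (KN(SiMe3)2, THF, −78 °C) is oxidised with 2-(benzenesulfonyl)-3-phenyloxaziridine, which does not touch isolated alkenes at this temperature, to 2-hydroxy-1-[2-methoxy-3-(3-methylbut-2-en-1-yl)-4-(prop-2-en-1-yloxy)phenyl]ethan-1-one F6. Mitsunobu etherification of F6 with phenol 10 (PPh3, diisopropyl azodicarboxylate, THF, 0 °C to rt) then gives 11 without any base.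

**Further compounds**
F1 | step 9 | racemic 3-hydroxy-7-methoxy-3-[2-methoxy-3-(3-methylbut-2-en-1-yl)-4-(prop-2-en-1-yloxy)phenyl]-5-(prop-2-en-1-yloxy)-2,3-dihydro-4H-chromen-4-one | COc1cc(OCC=C)c2c(c1)OCC(O)(c1ccc(OCC=C)c(CC=C(C)C)c1OC)C2=O
F2 | step 9 | (3R)-3-hydroxy-7-methoxy-3-[2-methoxy-3-(3-methylbut-2-en-1-yl)-4-(prop-2-en-1-yloxy)phenyl]-5-(prop-2-en-1-yloxy)-2,3-dihydro-4H-chromen-4-one | COc1cc(OCC=C)c2c(c1)OC[C@](O)(c1ccc(OCC=C)c(CC=C(C)C)c1OC)C2=O
F3 | step 8 | racemic 2-bromo-1-[2-methoxy-3-(3-methylbut-2-en-1-yl)-4-(prop-2-en-1-yloxy)phenyl]ethan-1-ol | OC(CBr)c1ccc(OCC=C)c(CC=C(C)C)c1OC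
F4 | step 8 | racemic 2-[2-methoxy-3-(3-methylbut-2-en-1-yl)-4-(prop-2-en-1-yloxy)phenyl]oxirane | C1OC1c1ccc(OCC=C)c(CC=C(C)C)c1OC
F5 | step 8 | racemic 2-{2-hydroxy-2-[2-methoxy-3-(3-methylbut-2-en-1-yl)-4-(prop-2-en-1-yloxy)phenyl]ethoxy}-4-methoxy-6-(prop-2-en-1-yloxy)benzaldehyde | COc1cc(OCC=C)c(C=O)c(OCC(O)c2ccc(OCC=C)c(CC=C(C)C)c2OC)c1
F6 | step 6 | 2-hydroxy-1-[2-methoxy-3-(3-methylbut-2-en-1-yl)-4-(prop-2-en-1-yloxy)phenyl]ethan-1-one | OCC(=O)c1ccc(OCC=C)c(CC=C(C)C)c1OC
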